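**Retrosynthetic overview**
- The target is cut at both C–C bonds of the methylene bridge, giving a dearomatised (S)-acylphloroglucinol half, an aromatic 4-O-methyl acylphloroglucinol half and a one-carbon aminal.
- Neither carbocycle is bought. Each is closed the way a type III polyketide synthase closes it, by C6→C1 Claisen cyclisation of a hexanoyl-primed tetraketide, handled as its 2-pyrone (the enzyme's own derailment lactone).
- The dearomatised ring is never aromatic. Its tetraketide is quaternised at C2 (methyl plus prenyl) before ring closure, so the Claisen step delivers the cyclohexadienone with its stereocentre directly.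
- The stereocentre is set by Pd-catalysed asymmetric C3-prenylation of the 3-methyl-4-hydroxy-2-pyrone tetraketide.
- Ring order: dearomatised carbocycle (step 3), aromatic carbocycle (step 5), then union through the CH2 bridge (step 6).

Assumption: pyrones 1 and 8 are bought as catalogue compounds, and the ligand enantiomer in step 2 is taken to be the one that gives the (S)-centre.

**Route**

Step 1
Reactants: 1 4-hydroxy-3,6-dimethyl-2H-pyran-2-one; 2 methyl hexanoate
Product: 3 4-hydroxy-3-methyl-6-(2-oxoheptyl)-2H-pyran-2-one
Conditions: 1 (2 equiv), LDA (4.1 equiv), THF, −78 → −20 °C; then 2 (1 equiv), −78 → 0 °C; 1 M HCl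
Reagents that add atoms: methyl hexanoate (2), CCCCCC(=O)OC
Why: The O,C-dianion of the 4-hydroxy-2-pyrone reacts only at its 6-CH2 terminus in a Claisen-type acylation with the ester (Harris dianion acylation), the second equivalent of dianion absorbing the proton of the more acidic β-keto product, to give the hexanoyl-primed, C2-methylated tetraketide as its pyrone.

Step 2
Reactants: 3 4-hydroxy-3-methyl-6-(2-oxoheptyl)-2H-pyran-2-one; 4 3-methylbut-2-en-1-yl acetate (prenyl acetate)
Product: 5 (3S)-3-methyl-3-(3-methylbut-2-en-1-yl)-6-(2-oxoheptyl)-2H-pyran-2,4(3H)-dione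
Conditions: 4 (1.05 equiv), Pd2(dba)3·CHCl3 (2.5 mol %), DACH-phenyl Trost ligand (7.5 mol %, enantiomer as required for (S)-5), DBU (10 mol %), CH2Cl2, 0 °C → rt
Reagents that add atoms: 3-methylbut-2-en-1-yl acetate (4), CC(C)=CCOC(C)=O
Why: Proposed new method: the pyrone oxide (pKa about 5, generated by the acetate released on ionisation) is a soft stabilised nucleophile that attacks the ligand-bound π-prenyl-palladium at its CH2 terminus through C3 (any O-prenyl ether re-ionises and funnels to carbon), and the chiral pocket differentiates the two faces of the planar anion to set the (S) quaternary centre; the closest known reactions are the Pd(0) C3-allylation of 4-hydroxy-6-methyl-2-pyrone to 3,3-diallylpyran-2,4-diones and the Trost asymmetric allylic alkylation (linear prenylation) of 3-substituted oxindoles and α-substituted β-keto esters.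

Step 3
Reactants: 5 (3S)-3-methyl-3-(3-methylbut-2-en-1-yl)-6-(2-oxoheptyl)-2H-pyran-2,4(3H)-dione
Product: 7 (4S)-2-hexanoyl-3,5-dihydroxy-4-methyl-4-(3-methylbut-2-en-1-yl)cyclohexa-2,5-dien-1-one, via ring-opened methyl ester 6 (not isolated)
Conditions: NaOMe (3 equiv), MeOH, 0 → 45 °C; cold 1 M HCl to pH 3
Reagents that add atoms: none
Why: Proposed new method: methoxide opens the enol lactone at C2 to ester 6, in which C2 is quaternary so the aldol (resorcylate) mode is impossible and the only six-membered closure left is the polyketide-synthase-type C6→C1 Claisen (Dieckmann) attack of the 5,7-dione carbanion on the ester, driven by formation of the strongly acidic triketone anion and leaving the non-enolisable stereocentre untouched; the closest known reaction is the Harris alkoxide-mediated conversion of 6-(2-oxoalkyl)-4-hydroxy-2-pyrones into acylphloroglucinols.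

Step 4
Reactants: 8 4-methoxy-6-methyl-2H-pyran-2-one; 2 methyl hexanoate
Product: 9 4-methoxy-6-(2-oxoheptyl)-2H-pyran-2-one
Conditions: 8 (2 equiv), LDA (2.1 equiv), THF, −78 °C; then 2 (1 equiv), −78 → −20 °C; 1 M HCl
Reagents that add atoms: methyl hexanoate (2), CCCCCC(=O)OC
Why: LDA removes a proton from the vinylogous 6-methyl group and the resulting extended enolate is C-acylated by the ester (Claisen-type acylation), giving the tetraketide pyrone with the future para oxygen already methylated.

Step 5
Reactants: 9 4-methoxy-6-(2-oxoheptyl)-2H-pyran-2-one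
Product: 11 1-(2,6-dihydroxy-4-methoxyphenyl)hexan-1-one, via ring-opened enol-ether ester 10 (not isolated)
Conditions: NaOMe (4 equiv), MeOH, reflux; 1 M HCl
Reagents that add atoms: none
Why: Methoxide opens the lactone to the (E)-β-methoxyacrylate ester 10, whose C2 is locked in the enol ether and cannot do the aldol closure, so the 5,7-dione carbanion closes C6→C1 by Claisen cyclisation (Harris biomimetic pyrone-to-phloroglucinol rearrangement) and loss of methanol with tautomerisation gives the arene with the OMe para to the acyl group.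

Step 6
Reactants: 7 (4S)-2-hexanoyl-3,5-dihydroxy-4-methyl-4-(3-methylbut-2-en-1-yl)cyclohexa-2,5-dien-1-one; 12 N,N,N',N'-tetramethylmethanediamine; 11 1-(2,6-dihydroxy-4-methoxyphenyl)hexan-1-one
Product: 15 (4S)-2-hexanoyl-6-[(3-hexanoyl-2,4-dihydroxy-6-methoxyphenyl)methyl]-3,5-dihydroxy-4-methyl-4-(3-methylbut-2-en-1-yl)cyclohexa-2,5-dien-1-one (CNP0108719.1), via Mannich base 13 (not isolated), via methylidene trione 14 (not isolated)
Conditions: 12 (1.0 equiv), MeCN, 0 °C → rt; then 11 (1.5 equiv), 70 °C; pH 4 buffer
Reagents that add atoms: N,N,N',N'-tetramethylmethanediamine (12), CN(C)CN(C)C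
Why: The acidic trione 7 protonates the aminal and is aminomethylated at C6 (Mannich reaction), the zwitterionic Mannich base 13 loses dimethylamine on warming (E1cB) to the ortho-quinone-methide-like enone 14, and phloroglucinol 11 adds at C3 (Michael/Friedel–Crafts addition), the stepwise order suppressing homodimers and the remote quaternary centre being untouched.

**Compound list**
1 | 4-hydroxy-3,6-dimethyl-2H-pyran-2-one | CC1=CC(O)=C(C)C(=O)O1 | starting material
2 | methyl hexanoate | CCCCCC(=O)OC | starting material
3 | 4-hydroxy-3-methyl-6-(2-oxoheptyl)-2H-pyran-2-one | CCCCCC(=O)CC1=CC(O)=C(C)C(=O)O1 | intermediate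
4 | 3-methylbut-2-en-1-yl acetate (prenyl acetate) | CC(C)=CCOC(C)=O | starting material
5 | (3S)-3-methyl-3-(3-methylbut-2-en-1-yl)-6-(2-oxoheptyl)-2H-pyran-2,4(3H)-dione | CCCCCC(=O)CC1=CC(=O)[C@](C)(CC=C(C)C)C(=O)O1 | intermediate
6 | methyl (2S)-2-methyl-2-(3-methylbut-2-en-1-yl)-3,5,7-trioxododecanoate | CCCCCC(=O)CC(=O)CC(=O)[C@](C)(CC=C(C)C)C(=O)OC | intermediate
7 | (4S)-2-hexanoyl-3,5-dihydroxy-4-methyl-4-(3-methylbut-2-en-1-yl)cyclohexa-2,5-dien-1-one | CCCCCC(=O)C1=C(O)[C@@](C)(CC=C(C)C)C(O)=CC1=O | intermediate
8 | 4-methoxy-6-methyl-2H-pyran-2-one | CC1=CC(OC)=CC(=O)O1 | starting material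
9 | 4-methoxy-6-(2-oxoheptyl)-2H-pyran-2-one | CCCCCC(=O)CC1=CC(OC)=CC(=O)O1 | intermediate
10 | methyl (2E)-3-methoxy-5,7-dioxododec-2-enoate | CCCCCC(=O)CC(=O)C/C(OC)=C\C(=O)OC | intermediate
11 | 1-(2,6-dihydroxy-4-methoxyphenyl)hexan-1-one | CCCCCC(=O)c1c(O)cc(OC)cc1O | intermediate
12 | N,N,N',N'-tetramethylmethanediamine | CN(C)CN(C)C | starting material
13 | (4S)-6-[(dimethylamino)methyl]-2-hexanoyl-3,5-dihydroxy-4-methyl-4-(3-methylbut-2-en-1-yl)cyclohexa-2,5-dien-1-one | CCCCCC(=O)C1=C(O)[C@@](C)(CC=C(C)C)C(O)=C(CN(C)C)C1=O | intermediate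
14 | (4R)-2-hexanoyl-3-hydroxy-4-methyl-4-(3-methylbut-2-en-1-yl)-6-methylidenecyclohex-2-ene-1,5-dione (same spatial arrangement as 7; only the CIP label changes) | CCCCCC(=O)C1=C(O)[C@@](C)(CC=C(C)C)C(=O)C(=C)C1=O | intermediate
15 | (4S)-2-hexanoyl-6-[(3-hexanoyl-2,4-dihydroxy-6-methoxyphenyl)methyl]-3,5-dihydroxy-4-methyl-4-(3-methylbut-2-en-1-yl)cyclohexa-2,5-dien-1-one | CCCCCC(=O)C1=C(O)[C@@](C)(CC=C(C)C)C(O)=C(Cc2c(OC)cc(O)c(C(=O)CCCCC)c2O)C1=O | target

**Totals**
Total step count: 6.
Longest linear sequence: 4 steps (1 → 3 → 5 → 7 → 15; steps 1, 2, 3 and 6).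

**Steps most likely to fail**

Step 2 (asymmetric prenylation). The risks are modest enantioselectivity, some reverse-prenyl isomer, and erosion of ee if palladium re-ionises the C–prenyl bond of the very stabilised pyrone anion. The fallback gives up catalytic stereocontrol and resolves instead. It sets out from 3, which is prenylated with 4 and an achiral catalyst (Pd(PPh3)4, CH2Cl2) to give racemic 3-methyl-3-(3-methylbut-2-en-1-yl)-6-(2-oxoheptyl)-2H-pyran-2,4(3H)-dione F1. The conditions of step 3 convert this into racemic 2-hexanoyl-3,5-dihydroxy-4-methyl-4-(3-methylbut-2-en-1-yl)cyclohexa-2,5-dien-1-one F2. Preparative chiral SFC (amylose phase, CO2/MeOH with 0.1 % formic acid) then separates the enantiomers, and the (S)-enantiomer is 7, where the route is rejoined.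

Step 3 (Claisen closure onto the quaternised tetraketide). The risks are slow attack on the neopentyl-type ester, retro-Claisen cleavage next to the quaternary carbon, and γ-pyrone formation. The fallback reverses the order of ring formation and quaternisation. It sets out from 3, which is cyclised first (Mg(OMe)2, MeOH, reflux, Harris–Crombie Claisen mode) to the aromatic 1-(2,4,6-trihydroxy-3-methylphenyl)hexan-1-one F3. Pd/Trost-ligand asymmetric dearomative prenylation of F3 with 4 at the methyl-bearing carbon then gives 7, where the route is rejoined. This accepts competition from prenylation at the free ring position.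

Step 6 (methylene-bridge union). The risks are scrambling of the aminomethyl group by retro-Mannich reaction (giving both homodimers), double alkylation of 11, and self-reaction of 14. The fallback puts the bridge carbon on the aromatic half as an aldehyde. It sets out from 11, which is formylated (POCl3, DMF, then aqueous NaOAc; Vilsmeier–Haack) to 3-hexanoyl-2,4-dihydroxy-6-methoxybenzaldehyde F4. Three-component reductive alkylation of 7 with F4 and Hantzsch ester (L-proline cat., CH2Cl2, rt; Knoevenagel condensation, then hydride transfer to the quinone methide) gives 15 directly, where the route is rejoined.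

**Further compounds**
F1 | step 2 | racemic 3-methyl-3-(3-methylbut-2-en-1-yl)-6-(2-oxoheptyl)-2H-pyran-2,4(3H)-dione | CCCCCC(=O)CC1=CC(=O)C(C)(CC=C(C)C)C(=O)O1
F2 | step 2 | racemic 2-hexanoyl-3,5-dihydroxy-4-methyl-4-(3-methylbut-2-en-1-yl)cyclohexa-2,5-dien-1-one | CCCCCC(=O)C1=C(O)C(C)(CC=C(C)C)C(O)=CC1=O
F3 | step 3 | 1-(2,4,6-trihydroxy-3-methylphenyl)hexan-1-one | CCCCCC(=O)c1c(O)cc(O)c(C)c1O
F4 | step 6 | 3-hexanoyl-2,4-dihydroxy-6-methoxybenzaldehyde | CCCCCC(=O)c1c(O)cc(OC)c(C=O)c1O
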